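**Plan**

1. Numbering (labdane): ring A = C1–C5 and C10, ring B = C5–C10; C18/C19 = the two CH2OH on C4; C17 and C20 = the methyls on C8 and C10; side chain C11–C16 on C9 (C15 = free CH2OH end, C16 = CH2O–coumaroyl). TBS = tert-butyldimethylsilyl, pin = pinacolato.
2. Retrosynthesis: cut the O16–coumaroyl ester; then C13–C16 and C12–C13 (both 1,2-shifts from boron to carbon), C11–C12 (CH2 insertion) and C9–C11 (C9 ketone); in the decalin cut C4–C19 (dienolate acylation), C8–C17, then C4–C5 (reductive aldol), C3=C4 (Wittig) and C1–C10 (Michael).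
3. Forward: ring B is 2-methylcyclohexane-1,3-dione; ring A is closed onto it by a desymmetrising copper hydride reductive aldol; dehydration and deconjugative acylation give the C4 gem-diester and the C5=C6 alkene; C17 and C11 are added at the ring B ketone; the chain is then grown from C11 by three boron homologations (CH2, chiral C13 unit, CH2) and esterified.
4. Enabling feature: C13 is a methine with three CH2 arms, one carbon from O16 and 1,3 to O15. It can therefore enter as the O-bearing carbon of a propane-1,3-diol-derived lithiated benzoate (a chiral carbenoid) that inserts into the C12–B bond; the boron left on C13 becomes C16–OH, so the two hydroxymethyl arms are differentiated from the outset.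
5. Stereochemistry: C10 from the chiral copper catalyst; C8 by equatorial (thermodynamic) methylation next to the C9 ketone; C9 by α-face hydroboration anti to C20; C13 by (+)-sparteine (reagent control).

Key step: step 13

Assumption: (R)-DTBM-SEGPHOS is taken to give the (4aS)-ketol 5 as drawn; if the induction runs the other way, the mirror-image ligand is used and nothing else changes.

Step 1
Reactants: 1 2-methylcyclohexane-1,3-dione; 2 acrolein
Product: 3 3-(1-methyl-2,6-dioxocyclohexyl)propanal
Conditions: acrolein (1.3 equiv), H2O, rt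
Reagents that add atoms: none
Why: Michael addition of the cyclic 1,3-dione through its central carbon (the future C10) to acrolein should install C1–C3 and create the prochiral quaternary carbon.

Step 2
Reactants: 3 3-(1-methyl-2,6-dioxocyclohexyl)propanal
Product: 4 methyl (2E)-5-(1-methyl-2,6-dioxocyclohexyl)pent-2-enoate
Conditions: Ph3P=CHCO2Me, CH2Cl2, rt
Reagents that add atoms: methyl (triphenylphosphoranylidene)acetate (COC(=O)C=P(c1ccccc1)(c1ccccc1)c1ccccc1)
Why: Wittig olefination with a stabilised ylide is selective for the aldehyde over the hindered ring ketones and should give the E-enoate that carries C4 and C19.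

Step 3
Reactants: 4 methyl (2E)-5-(1-methyl-2,6-dioxocyclohexyl)pent-2-enoate
Product: 5 cis-fused ketol ester methyl (1S,4aS,8aS)-8a-hydroxy-4a-methyl-5-oxodecahydronaphthalene-1-carboxylate
Conditions: Cu(OAc)2·H2O (5 mol %), (R)-DTBM-SEGPHOS (5.5 mol %), PhSiH3 (1.2 equiv), toluene, −40 °C; aq. NH4F work-up
Reagents that add atoms: none
Why: Copper hydride on the chiral bisphosphine adds hydride to C3 of the enoate and the copper ester enolate at C4 attacks one of the two enantiotopic ring carbonyls through a closed chair-like transition state (catalytic desymmetrising reductive aldol cyclisation of an enoate-tethered cyclic 1,3-dione), so ring A closes and the catalyst fixes C10, while the cis-related C4 and C5 centres are erased in step 4.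

Step 4
Reactants: 5 cis-fused ketol ester
Product: 6 methyl (4aS)-4a-methyl-5-oxo-2,3,4,4a,5,6,7,8-octahydronaphthalene-1-carboxylate
Conditions: SOCl2, pyridine, CH2Cl2, 0 °C; then DBU, rt
Reagents that add atoms: none
Why: Dehydration of the tertiary β-hydroxy ester through its chlorosulfite should remove the C5 oxygen, and DBU then brings the double bond into conjugation with the ester (C4=C5), leaving C10 as the only stereocentre.

Step 5
Reactants: 6 keto enoate
Product: 7 methyl (4aS,6R)-4a,6-dimethyl-5-oxo-2,3,4,4a,5,6,7,8-octahydronaphthalene-1-carboxylate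
Conditions: LiN(iPr)2 (1.1 equiv), THF, −78 °C; MeI, −78 to 0 °C; then DBU, toluene, 60 °C
Reagents that add atoms: iodomethane (CI)
Why: Kinetic enolate alkylation can only occur at C8 because C10 is quaternary, and the C8 methyl should end up equatorial (α, trans to C20) both by attack anti to the axial C20 methyl and by base equilibration, since the β epimer would suffer a 1,3-diaxial methyl–methyl clash.

Step 6
Reactants: 7 methyl ketone
Product: 8 methyl (4aR,6R)-4a,6-dimethyl-5-methylidene-2,3,4,4a,5,6,7,8-octahydronaphthalene-1-carboxylate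
Conditions: Ph3PCH3Br (3 equiv), NaN(SiMe3)2 (2.8 equiv), toluene, 0 to 90 °C
Reagents that add atoms: methyltriphenylphosphonium bromide (C[P+](c1ccccc1)(c1ccccc1)c1ccccc1.[Br-])
Why: Wittig methylenation with the unstabilised ylide at elevated temperature is the standard answer to 2,2,6-trisubstituted cyclohexanones and should leave the hindered conjugated ester alone, turning C9 into the exocyclic alkene that carries C11.

Step 7
Reactants: 8 methylene enoate
Product: 9 dimethyl (4aR,6R)-4a,6-dimethyl-5-methylidene-3,4,4a,5,6,7-hexahydronaphthalene-1,1(2H)-dicarboxylate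
Conditions: LiN(iPr)2 (1.3 equiv), DMPU, THF, −78 °C; ClCO2Me, −78 to −20 °C
Reagents that add atoms: methyl chloroformate (COC(=O)Cl)
Why: γ-Deprotonation at C6 (cis to the ester) gives the lithium dienolate, which should be acylated at its α-carbon C4 (deconjugative α-functionalisation of an α,β-unsaturated ester), making C4 quaternary with both C18 and C19 and moving the alkene to C5=C6.

Step 8
Reactants: 9 gem-diester
Product: 10 [(4aR,6R)-4a,6-dimethyl-5-methylidene-3,4,4a,5,6,7-hexahydronaphthalene-1,1(2H)-diyl]dimethanol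
Conditions: LiAlH4, THF, 0 °C to rt
Reagents that add atoms: none
Why: Hydride reduction of the disubstituted malonate should give the 1,3-diol (C18 and C19 hydroxymethyls) without touching either alkene.

Step 9
Reactants: 10 diol
Product: 11 bis-TBS ether of 10
Conditions: TBSCl (2.5 equiv), imidazole, DMF, rt
Reagents that add atoms: tert-butyldimethylsilyl chloride (CC(C)(C)[Si](C)(C)Cl)
Why: Silylation of the two primary hydroxyls protects them against the organolithium steps and allows one fluoride deprotection at the end.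

Step 10
Reactants: 11 bis-TBS ether
Product: 12 C11 pinacol boronate
Conditions: HBpin (1.5 equiv), Rh(PPh3)3Cl (3 mol %), THF, rt to 40 °C
Reagents that add atoms: pinacolborane ([H]B1OC(C)(C)C(C)(C)O1)
Why: Rh-catalysed hydroboration (B–H oxidative addition, hydride insertion, C–B reductive elimination) should place boron on the terminal C11 and hydrogen on C9 from the α face, anti to the pseudo-axial C20 methyl on the neighbouring C10, which sets C9 (9α-H, chain β), while the hindered trisubstituted C5=C6 alkene does not react.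

Step 11
Reactants: 12 C11 pinacol boronate
Product: 13 C12 pinacol boronate
Conditions: BrCH2Cl (1.5 equiv), nBuLi (1.3 equiv), THF, −78 °C to rt
Reagents that add atoms: bromochloromethane (ClCBr)
Why: Matteson homologation, in which chloromethyllithium adds to boron and the primary alkyl group shifts to carbon with loss of chloride, should insert C12 between C11 and boron.

Step 12
Reactants: 14 3-[(tert-butyldimethylsilyl)oxy]propan-1-ol; 15 2,4,6-triisopropylbenzoic acid
Product: 16 3-[(tert-butyldimethylsilyl)oxy]propyl 2,4,6-triisopropylbenzoate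
Conditions: PPh3, DIAD, THF, 0 °C to rt
Reagents that add atoms: none
Why: Mitsunobu esterification is the usual way to put the hindered benzoate, which directs lithiation and later acts as leaving group, onto a primary alcohol.

Step 13
Reactants: 16 3-[(tert-butyldimethylsilyl)oxy]propyl 2,4,6-triisopropylbenzoate; 13 C12 pinacol boronate
Product: 19 secondary boronic ester with boron on (13R)-C13, via lithiated benzoate 17 (not isolated), via boronate complex 18 (not isolated)
Conditions: 16 (1.3 equiv), (+)-sparteine (1.3 equiv), sBuLi (1.25 equiv), Et2O, −78 °C, 5 h; add 13, −78 °C, 1 h; then 35 °C, 16 h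
Reagents that add atoms: none
Why: sBuLi/(+)-sparteine removes the pro-R hydrogen next to the benzoate oxygen of 16 to give the configurationally stable (R)-lithio benzoate 17, a chiral carbenoid, which adds to the vacant boron p orbital of primary boronic ester 13 with retention to form boronate 18; on warming, the C12 alkyl group shifts from boron to C13 antiperiplanar to the departing triisopropylbenzoate (1,2-metalate rearrangement, inversion at carbon), which forms the C12–C13 bond and leaves boron on C13. The closest known reaction type is lithiation–borylation, the reagent-controlled homologation of boronic esters with sparteine-ligated lithiated carbamates and hindered benzoates. No ring is closed. The C13 stereocentre is controlled only by the sparteine enantiomer (retention on borylation, inversion on migration), so the R configuration is set independently of the remote decalin centres. The step needs enantiotopic proton selection, complete ate-complex formation before migration, and migration of the alkyl group and not of a pinacol oxygen; the rigid diamine, the slight excess of 17 at −78 °C with warming only afterwards, and the good benzoate leaving group secure these, and the C15 silyl ether is γ to lithium and is not eliminated. The boron that stays on C13 is the handle that becomes C16–O in step 14, so C15 and C16 never need to be told apart.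

Step 14
Reactants: 19 secondary boronic ester
Product: 21 primary alcohol with free C16–OH, via homologated boronic ester 20 (not isolated)
Conditions: BrCH2Cl (1.5 equiv), nBuLi (1.3 equiv), THF, −78 °C to rt; then 2 M NaOH, 30% H2O2, 0 °C to rt
Reagents that add atoms: bromochloromethane (ClCBr); hydrogen peroxide (OO)
Why: A second Matteson homologation inserts C16 between C13 and boron with retention at C13, and oxidation of the C–B bond then gives the C16 hydroxyl while C15 remains silylated.

Step 15
Reactants: 22 p-coumaric acid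
Product: 24 (2E)-3-{4-[(tert-butyldimethylsilyl)oxy]phenyl}prop-2-enoic acid, via bis-silylated coumarate 23 (not isolated)
Conditions: TBSCl (2.2 equiv), imidazole, DMF, rt; then AcOH/THF/H2O (3:1:1), rt
Reagents that add atoms: tert-butyldimethylsilyl chloride (CC(C)(C)[Si](C)(C)Cl)
Why: Silylation of both the phenol and the acid, followed by mild hydrolysis of the far more labile silyl ester, should give the phenol-protected acid.

Step 16
Reactants: 21 primary alcohol; 24 silyl-protected coumaric acid
Product: 25 tetra-TBS ether of the target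
Conditions: DCC (1.3 equiv), DMAP (0.2 equiv), CH2Cl2, 0 °C to rt
Reagents that add atoms: none
Why: Steglich esterification acylates the only free hydroxyl (O16) and keeps the E-cinnamate geometry.

Step 17
Reactants: 25 tetra-TBS ether
Product: 26 target
Conditions: TBAF (6 equiv), AcOH (6 equiv), THF, 0 °C to rt
Reagents that add atoms: none
Why: Buffered fluoride should cleave the three alkyl silyl ethers and the aryl silyl ether in one operation without hydrolysing or migrating the coumarate ester.

**Compound list**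

1 | 2-methylcyclohexane-1,3-dione | CC1C(=O)CCCC1=O | starting material
2 | acrolein (prop-2-enal) | C=CC=O | starting material
3 | 3-(1-methyl-2,6-dioxocyclohexyl)propanal | CC1(CCC=O)C(=O)CCCC1=O | intermediate
4 | methyl (2E)-5-(1-methyl-2,6-dioxocyclohexyl)pent-2-enoate | COC(=O)/C=C/CCC1(C)C(=O)CCCC1=O | intermediate
5 | methyl (1S,4aS,8aS)-8a-hydroxy-4a-methyl-5-oxodecahydronaphthalene-1-carboxylate (cis-fused; OH, ester and angular methyl on one face) | C1CC[C@]2(O)[C@@H](C(=O)OC)CCC[C@]2(C)C1=O | intermediate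
6 | methyl (4aS)-4a-methyl-5-oxo-2,3,4,4a,5,6,7,8-octahydronaphthalene-1-carboxylate | C1CCC2=C(C(=O)OC)CCC[C@]2(C)C1=O | intermediate
7 | methyl (4aS,6R)-4a,6-dimethyl-5-oxo-2,3,4,4a,5,6,7,8-octahydronaphthalene-1-carboxylate | C[C@@H]1CCC2=C(C(=O)OC)CCC[C@]2(C)C1=O | intermediate
8 | methyl (4aR,6R)-4a,6-dimethyl-5-methylidene-2,3,4,4a,5,6,7,8-octahydronaphthalene-1-carboxylate | C[C@@H]1CCC2=C(C(=O)OC)CCC[C@]2(C)C1=C | intermediate
9 | dimethyl (4aR,6R)-4a,6-dimethyl-5-methylidene-3,4,4a,5,6,7-hexahydronaphthalene-1,1(2H)-dicarboxylate | C[C@@H]1CC=C2C(C(=O)OC)(C(=O)OC)CCC[C@]2(C)C1=C | intermediate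
10 | [(4aR,6R)-4a,6-dimethyl-5-methylidene-3,4,4a,5,6,7-hexahydronaphthalene-1,1(2H)-diyl]dimethanol | C[C@@H]1CC=C2C(CO)(CO)CCC[C@]2(C)C1=C | intermediate
11 | (4aR,6R)-1,1-bis{[(tert-butyldimethylsilyl)oxy]methyl}-4a,6-dimethyl-5-methylidene-1,2,3,4,4a,5,6,7-octahydronaphthalene | C[C@@H]1CC=C2C(CO[Si](C)(C)C(C)(C)C)(CO[Si](C)(C)C(C)(C)C)CCC[C@]2(C)C1=C | intermediate
12 | 2-{[(1S,2R,8aR)-5,5-bis{[(tert-butyldimethylsilyl)oxy]methyl}-2,8a-dimethyl-1,2,3,5,6,7,8,8a-octahydronaphthalen-1-yl]methyl}-4,4,5,5-tetramethyl-1,3,2-dioxaborolane (C11–Bpin) | C[C@@H]1CC=C2C(CO[Si](C)(C)C(C)(C)C)(CO[Si](C)(C)C(C)(C)C)CCC[C@]2(C)[C@H]1CB1OC(C)(C)C(C)(C)O1 | intermediate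
13 | 2-{2-[(1S,2R,8aR)-5,5-bis{[(tert-butyldimethylsilyl)oxy]methyl}-2,8a-dimethyl-1,2,3,5,6,7,8,8a-octahydronaphthalen-1-yl]ethyl}-4,4,5,5-tetramethyl-1,3,2-dioxaborolane (C12–Bpin) | C[C@@H]1CC=C2C(CO[Si](C)(C)C(C)(C)C)(CO[Si](C)(C)C(C)(C)C)CCC[C@]2(C)[C@H]1CCB1OC(C)(C)C(C)(C)O1 | intermediate
14 | 3-[(tert-butyldimethylsilyl)oxy]propan-1-ol | OCCCO[Si](C)(C)C(C)(C)C | starting material
15 | 2,4,6-triisopropylbenzoic acid | CC(C)c1cc(C(C)C)c(C(=O)O)c(C(C)C)c1 | starting material
16 | 3-[(tert-butyldimethylsilyl)oxy]propyl 2,4,6-triisopropylbenzoate | CC(C)c1cc(C(C)C)c(C(=O)OCCCO[Si](C)(C)C(C)(C)C)c(C(C)C)c1 | intermediate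
17 | (1R)-3-[(tert-butyldimethylsilyl)oxy]-1-lithiopropyl 2,4,6-triisopropylbenzoate, (+)-sparteine complex | [Li][C@H](CCO[Si](C)(C)C(C)(C)C)OC(=O)c1c(C(C)C)cc(C(C)C)cc1C(C)C | intermediate (not isolated)
18 | lithium boronate complex formed from 13 and 17 (boron carries pinacol, the C12 alkyl group and the benzoate-bearing C13) | [Li+].C[C@@H]1CC=C2C(CO[Si](C)(C)C(C)(C)C)(CO[Si](C)(C)C(C)(C)C)CCC[C@]2(C)[C@H]1CC[B-]1(OC(C)(C)C(C)(C)O1)[C@H](CCO[Si](C)(C)C(C)(C)C)OC(=O)c1c(C(C)C)cc(C(C)C)cc1C(C)C | intermediate (not isolated)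
19 | 2-{(3R)-1-[(1S,2R,8aR)-5,5-bis{[(tert-butyldimethylsilyl)oxy]methyl}-2,8a-dimethyl-1,2,3,5,6,7,8,8a-octahydronaphthalen-1-yl]-5-[(tert-butyldimethylsilyl)oxy]pentan-3-yl}-4,4,5,5-tetramethyl-1,3,2-dioxaborolane | C[C@@H]1CC=C2C(CO[Si](C)(C)C(C)(C)C)(CO[Si](C)(C)C(C)(C)C)CCC[C@]2(C)[C@H]1CC[C@H](CCO[Si](C)(C)C(C)(C)C)B1OC(C)(C)C(C)(C)O1 | intermediate
20 | 2-{(2R)-2-{2-[(1S,2R,8aR)-5,5-bis{[(tert-butyldimethylsilyl)oxy]methyl}-2,8a-dimethyl-1,2,3,5,6,7,8,8a-octahydronaphthalen-1-yl]ethyl}-4-[(tert-butyldimethylsilyl)oxy]butyl}-4,4,5,5-tetramethyl-1,3,2-dioxaborolane | C[C@@H]1CC=C2C(CO[Si](C)(C)C(C)(C)C)(CO[Si](C)(C)C(C)(C)C)CCC[C@]2(C)[C@H]1CC[C@H](CCO[Si](C)(C)C(C)(C)C)CB1OC(C)(C)C(C)(C)O1 | intermediate (not isolated)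
21 | (2R)-2-{2-[(1S,2R,8aR)-5,5-bis{[(tert-butyldimethylsilyl)oxy]methyl}-2,8a-dimethyl-1,2,3,5,6,7,8,8a-octahydronaphthalen-1-yl]ethyl}-4-[(tert-butyldimethylsilyl)oxy]butan-1-ol | C[C@@H]1CC=C2C(CO[Si](C)(C)C(C)(C)C)(CO[Si](C)(C)C(C)(C)C)CCC[C@]2(C)[C@H]1CC[C@H](CCO[Si](C)(C)C(C)(C)C)CO | intermediate
22 | p-coumaric acid, (2E)-3-(4-hydroxyphenyl)prop-2-enoic acid | OC(=O)/C=C/c1ccc(O)cc1 | starting material
23 | tert-butyldimethylsilyl (2E)-3-{4-[(tert-butyldimethylsilyl)oxy]phenyl}prop-2-enoate | CC(C)(C)[Si](C)(C)OC(=O)/C=C/c1ccc(O[Si](C)(C)C(C)(C)C)cc1 | intermediate (not isolated)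
24 | (2E)-3-{4-[(tert-butyldimethylsilyl)oxy]phenyl}prop-2-enoic acid | OC(=O)/C=C/c1ccc(O[Si](C)(C)C(C)(C)C)cc1 | intermediate
25 | (2R)-2-{2-[(1S,2R,8aR)-5,5-bis{[(tert-butyldimethylsilyl)oxy]methyl}-2,8a-dimethyl-1,2,3,5,6,7,8,8a-octahydronaphthalen-1-yl]ethyl}-4-[(tert-butyldimethylsilyl)oxy]butyl (2E)-3-{4-[(tert-butyldimethylsilyl)oxy]phenyl}prop-2-enoate | C[C@@H]1CC=C2C(CO[Si](C)(C)C(C)(C)C)(CO[Si](C)(C)C(C)(C)C)CCC[C@]2(C)[C@H]1CC[C@H](CCO[Si](C)(C)C(C)(C)C)COC(=O)/C=C/c1ccc(O[Si](C)(C)C(C)(C)C)cc1 | intermediate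
26 | (2R)-2-{2-[(1S,2R,8aR)-5,5-bis(hydroxymethyl)-2,8a-dimethyl-1,2,3,5,6,7,8,8a-octahydronaphthalen-1-yl]ethyl}-4-hydroxybutyl (2E)-3-(4-hydroxyphenyl)prop-2-enoate | C[C@@H]1CC=C2C(CO)(CO)CCC[C@]2(C)[C@H]1CC[C@H](CCO)COC(=O)/C=C/c1ccc(O)cc1 | target

**Step count and risks**

Total steps: 17. Longest linear sequence: 15 (steps 1–11, 13, 14, 16 and 17).

Step 3 is the most likely to fail. The chiral copper hydride may discriminate poorly between the two enantiotopic ring carbonyls, which would erode the enantiopurity at C10, or a ketone may be reduced directly. The fallback sets out from 4 and separates the two tasks. A desymmetrising transfer hydrogenation of one ring ketone with RuCl[(R,R)-TsDPEN](p-cymene) in HCO2H/Et3N (catalyst enantiomer chosen to give the drawn product) should give methyl (2E)-5-[(1R,2R)-2-hydroxy-1-methyl-6-oxocyclohexyl]pent-2-enoate F1. A reductive aldol cyclisation with the achiral [CuH(PPh3)]6 onto the one remaining ketone, now under substrate control, should give methyl (1S,4aR,5R,8aS)-5,8a-dihydroxy-4a-methyldecahydronaphthalene-1-carboxylate F2. Dess–Martin oxidation of the secondary alcohol then comes back to the route at 5.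

Step 10 is second. Catalytic hydroboration of a 1,1-disubstituted alkene flanked by a quaternary carbon may be slow, the alkene may isomerise into ring B, or hydrogen may be delivered to the β face of C9. The fallback sets out from 11. Uncatalysed hydroboration with 9-BBN (THF, 60 °C) and NaOH/H2O2 oxidation should give [(1S,2R,8aR)-5,5-bis{[(tert-butyldimethylsilyl)oxy]methyl}-2,8a-dimethyl-1,2,3,5,6,7,8,8a-octahydronaphthalen-1-yl]methanol F3. Dess–Martin oxidation gives (1S,2R,8aR)-5,5-bis{[(tert-butyldimethylsilyl)oxy]methyl}-2,8a-dimethyl-1,2,3,5,6,7,8,8a-octahydronaphthalene-1-carbaldehyde F4, whose C9 centre can be equilibrated with DBU to the equatorial β-formyl arrangement if needed. Wittig methylenation with Ph3P=CH2 gives (1S,2R,8aR)-5,5-bis{[(tert-butyldimethylsilyl)oxy]methyl}-1-ethenyl-2,8a-dimethyl-1,2,3,5,6,7,8,8a-octahydronaphthalene F5. Anti-Markovnikov hydroboration of the monosubstituted alkene with HBpin and [Ir(cod)Cl]2/dppe comes back to the route at 13, so that step 11 is not needed.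

Step 7 is third. The dienolate may be acylated on oxygen or at the γ-carbon, or γ-deprotonation of the tetrasubstituted enoate may be incomplete. The fallback sets out from 8 and builds the second hydroxymethyl by aldol chemistry. Reduction with iBu2AlH (CH2Cl2, −78 °C) should give [(4aR,6R)-4a,6-dimethyl-5-methylidene-2,3,4,4a,5,6,7,8-octahydronaphthalen-1-yl]methanol F6. Oxidation with MnO2 gives (4aR,6R)-4a,6-dimethyl-5-methylidene-2,3,4,4a,5,6,7,8-octahydronaphthalene-1-carbaldehyde F7. Treatment with aqueous formaldehyde and KOH in MeOH/H2O (Tollens reaction) should hydroxymethylate the dienolate at C4, which moves the alkene to C5=C6, and then reduce the now non-enolisable aldehyde by crossed Cannizzaro reaction; this comes back to the route at diol 10, so that step 8 is not needed.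

**Further compounds**

F1 | step 3 | methyl (2E)-5-[(1R,2R)-2-hydroxy-1-methyl-6-oxocyclohexyl]pent-2-enoate | COC(=O)/C=C/CC[C@@]1(C)C(=O)CCC[C@H]1O
F2 | step 3 | methyl (1S,4aR,5R,8aS)-5,8a-dihydroxy-4a-methyldecahydronaphthalene-1-carboxylate | C1CC[C@]2(O)[C@@H](C(=O)OC)CCC[C@]2(C)[C@@H]1O
F3 | step 10 | [(1S,2R,8aR)-5,5-bis{[(tert-butyldimethylsilyl)oxy]methyl}-2,8a-dimethyl-1,2,3,5,6,7,8,8a-octahydronaphthalen-1-yl]methanol | C[C@@H]1CC=C2C(CO[Si](C)(C)C(C)(C)C)(CO[Si](C)(C)C(C)(C)C)CCC[C@]2(C)[C@H]1CO
F4 | step 10 | (1S,2R,8aR)-5,5-bis{[(tert-butyldimethylsilyl)oxy]methyl}-2,8a-dimethyl-1,2,3,5,6,7,8,8a-octahydronaphthalene-1-carbaldehyde | C[C@@H]1CC=C2C(CO[Si](C)(C)C(C)(C)C)(CO[Si](C)(C)C(C)(C)C)CCC[C@]2(C)[C@H]1C=O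
F5 | step 10 | (1S,2R,8aR)-5,5-bis{[(tert-butyldimethylsilyl)oxy]methyl}-1-ethenyl-2,8a-dimethyl-1,2,3,5,6,7,8,8a-octahydronaphthalene | C[C@@H]1CC=C2C(CO[Si](C)(C)C(C)(C)C)(CO[Si](C)(C)C(C)(C)C)CCC[C@]2(C)[C@H]1C=C
F6 | step 7 | [(4aR,6R)-4a,6-dimethyl-5-methylidene-2,3,4,4a,5,6,7,8-octahydronaphthalen-1-yl]methanol | C[C@@H]1CCC2=C(CO)CCC[C@]2(C)C1=C
F7 | step 7 | (4aR,6R)-4a,6-dimethyl-5-methylidene-2,3,4,4a,5,6,7,8-octahydronaphthalene-1-carbaldehyde | C[C@@H]1CCC2=C(C=O)CCC[C@]2(C)C1=C
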